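**Plan**

1. Numbering: C1 carries the acetate, C2–C3 the epoxide (methyl on C3), then C4, C5, C6 (ring-fusion CH), C7 (side-chain carbon), C8, C9, C10 (methylated ring-fusion carbon); the chain runs from C11 (methyl-bearing) to C15 (carbinol).
2. Cuts, working back: the O-acetyl group; both C15–CH3 bonds and C13=C14 (ester ylide); C11–CH3 (cuprate on an ynoate); C12–C13 and C11≡C12 (alkyne from a C11 aldehyde); the epoxide oxygen and C1–H; then C1–C2 and C2–C3; finally C7=C8, C9–C10 and C10–CH3.
3. Enabling feature: in the seven-membered ring C1 sits between the two methyl-bearing carbons C10 and C3, and only C2 separates C1 from C3, so taking C2 out leaves a 2,6-dimethylcyclohexanone whose C1–C3 bond is an enol double bond; C10 has no hydrogen, so that enol can form only toward C3.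
4. Forward order of rings: the six-membered ring is that of (R)-carvone (C1, C3, C4, C5, C6, C10); the five-membered ring (C6 to C10) closes by metathesis after two enolate alkylations; the six is then enlarged to the seven by inserting C2; the chain is grown last from a C7 ethynyl group.
5. Stereochemistry: C6 comes from (R)-carvone; C10 from allylation anti to the C6 substituent; C7 from base equilibration of the C7 aldehyde; C1 from pseudoequatorial hydride delivery; C2 and C3 from hydroxyl-directed epoxidation; 11Z from syn carbocupration; 13E from a stabilised ylide.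

Key step: step 10

Remark on the chemistry: target numbering is used for the bicyclic compounds, and centres that form as mixtures and are erased later (the methylated ring carbon of 5, C3 in 9 to 12 and 16, C7 in 9 and 10, the cyclopropane carbons of 15) are left undefined in the SMILES.

**Route**

Step 1
Reactants: 1 (R)-carvone
Product: 2 (R)-10-hydroxycarvone, (5R)-5-(3-hydroxyprop-1-en-2-yl)-2-methylcyclohex-2-en-1-one
Conditions: SeO2 (cat.), t-BuOOH, CH2Cl2, 0 °C → rt
Reagents that add atoms: tert-butyl hydroperoxide, CC(C)(C)OO (source of the new oxygen, relayed by selenium dioxide, O=[Se]=O)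
Why: Selenium dioxide allylic oxidation (ene reaction, then [2,3]-sigmatropic shift, reoxidised by t-BuOOH) should functionalise the electron-rich 1,1-disubstituted alkene at its methyl group and leave the electron-poor enone alone; the existing stereocenter is not touched.

Step 2
Reactants: 2 (R)-10-hydroxycarvone
Product: 3 triethylsilyl ether of 2, (5R)-2-methyl-5-[3-(triethylsilyloxy)prop-1-en-2-yl]cyclohex-2-en-1-one
Conditions: Et3SiCl, imidazole, CH2Cl2, 0 °C → rt
Reagents that add atoms: chlorotriethylsilane, CC[Si](CC)(CC)Cl
Why: Standard silylation of a primary allylic alcohol; the triethylsilyl ether is stable to the amide bases, metathesis and hydrogenation that follow and is later oxidised directly.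

Step 3
Reactants: 3 triethylsilyl ether of 2; 4 iodomethane
Product: 5 (5R)-2,6-dimethyl-5-[3-(triethylsilyloxy)prop-1-en-2-yl]cyclohex-2-en-1-one, both epimers at the new centre (the later C10)
Conditions: LiN(i-Pr)2 (LDA), THF, −78 °C; MeI, −78 → −20 °C
Reagents that add atoms: iodomethane, IC
Why: Kinetic deprotonation of the enone at the α′ methylene gives the cross-conjugated lithium enolate, which is C-methylated (enolate alkylation); the new centre forms as a mixture and becomes planar again in step 4.

Step 4
Reactants: 5 methylated enone; 6 allyl bromide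
Product: 7 6-allyl-2,6-dimethyl-5-[3-(triethylsilyloxy)prop-1-en-2-yl]cyclohex-2-en-1-one, allyl trans and methyl cis to the 5-substituent
Conditions: LiN(i-Pr)2 (LDA), THF, −78 → 0 °C; allyl bromide, DMPU, −78 °C → rt
Reagents that add atoms: allyl bromide, C=CCBr
Why: Second enolate alkylation: allyl bromide should attack the trisubstituted enolate on the face opposite the adjacent ring substituent, so that allyl ends trans and methyl cis to it, which fixes C10 and makes the later ring fusion trans.

Step 5
Reactants: 7 allylated enone
Product: 8 trans-fused bicyclic dienone: C1 ketone, C3=C4 and C7=C8 alkenes, methyls on C3 and C10, CH2OSiEt3 on C7, H6 trans to the C10 methyl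
Conditions: second-generation Grubbs catalyst, RuCl2(=CHPh)(PCy3)(H2IMes) (cat.), CH2Cl2, 40 °C
Reagents that add atoms: none
Why: Ring-closing metathesis between the allyl group and the 1,1-disubstituted alkene closes the cyclopentene C7=C8 with loss of ethene; the trans-disposed alkenes reach each other without strain, the trisubstituted enone alkene does not take part, and no stereocenter is formed.

Step 6
Reactants: 8 bicyclic dienone
Product: 9 saturated trans-hydrindanone: C1 ketone, methyls on C3 and C10, CH2OSiEt3 on C7 (C3 and C7 epimer mixtures)
Conditions: H2 (1 atm), Pd/C, EtOAc, rt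
Reagents that add atoms: none
Why: Heterogeneous hydrogenation saturates both C=C bonds and leaves the ketone and silyl ether; C3 and C7 should arise as mixtures, which is harmless because C7 is corrected in step 8 and C3 becomes trigonal in step 9.

Step 7
Reactants: 9 saturated hydrindanone
Product: 10 keto aldehyde: as 9 with CHO on C7 (C3 and C7 epimer mixtures)
Conditions: (COCl)2, DMSO, CH2Cl2, −78 → −30 °C; Et3N, −78 °C → rt
Reagents that add atoms: none
Why: Under Swern conditions the chlorosulfonium salt cleaves a primary triethylsilyl ether and the resulting alkoxysulfonium ion collapses to the aldehyde in the same flask (Swern oxidation of a primary triethylsilyl ether), while the hindered ketone is inert.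

Step 8
Reactants: 10 keto aldehyde
Product: 12 7-ethynyl-3,10-dimethyl trans-hydrindan-1-one (ethynyl cis to H6 and anti to the C10 methyl), via equilibrated aldehyde 11 (not isolated)
Conditions: K2CO3, MeOH, rt; then dimethyl (1-diazo-2-oxopropyl)phosphonate, 0 °C → rt
Reagents that add atoms: dimethyl (1-diazo-2-oxopropyl)phosphonate, COP(=O)(OC)C(=[N+]=[N-])C(C)=O
Why: Carbonate in methanol equilibrates the enolisable formyl group to the less crowded C7 epimer, trans to C5 on the cyclopentane and anti to the C10 methyl, and the Ohira–Bestmann modification of the Seyferth–Gilbert homologation then turns that aldehyde into the terminal alkyne, after which C7 can no longer epimerise; the doubly α-branched ketone does not react.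

Step 9
Reactants: 12 ethynyl hydrindanone
Product: 13 trimethylsilyl enol ether C1(OSiMe3)=C3(CH3) carrying a (trimethylsilyl)ethynyl group on C7
Conditions: LiN(i-Pr)2 (LDA, 2.5 equiv), THF, −78 → 0 °C; Me3SiCl, Et3N, −78 °C → rt
Reagents that add atoms: chlorotrimethylsilane, C[Si](C)(C)Cl
Why: Because C10 is quaternary the ketone can be deprotonated only at C3, so trapping the lithium enolate with Me3SiCl gives a single tetrasubstituted silyl enol ether, and the lithium acetylide formed by the excess base is C-silylated at the same time, which masks the alkyne for step 10.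

Step 10
Reactants: 13 silyl enol ether; 14 diiodomethane
Product: 17 trans-fused 3,10-dimethyl-7-[(trimethylsilyl)ethynyl]bicyclo[5.3.0]dec-2-en-1-one, via siloxycyclopropane 15 (not isolated), via β-chloro ketone 16 (not isolated)
Conditions: Et2Zn, CH2I2, toluene, 0 °C → rt; crude 15: FeCl3, pyridine, DMF, 0 °C → rt; crude 16: NaOAc, MeOH, 65 °C
Reagents that add atoms: diiodomethane, ICI
Why: The zinc carbenoid EtZnCH2I transfers CH2 to the electron-rich C1=C3 enol ether in a concerted [2+1] addition, which closes the three-membered ring and forms C1–C2 and C2–C3 (15). FeCl3 then takes the silyl group from oxygen and oxidises the cyclopropanol by one electron; the oxygen radical fragments the ring-fusion bond C1–C3, so C1 becomes the ketone of a seven-membered ring and C3 a tertiary radical that abstracts chlorine from a second FeCl3 (16), and acetate removes HCl by E1cB elimination to the conjugated C2=C3 enone. The closest known reaction type is the Ito–Saegusa ring expansion of 1-siloxybicyclo[n.1.0]alkanes. Mode of closure: the cyclopropane closes by cheletropic-type methylene transfer, and the seven-membered ring arises by enlargement of the six through β-scission, not by cyclisation of a chain. No stereocenter is kept, since the cyclopropane carbons and the chlorinated C3 are transient and C1 to C3 end trigonal. The step needs chemoselectivity for the enol ether, secured because it is the only electron-rich alkene (the silyl-capped alkyne is inert to the carbenoid), and scission of C1–C3 over C1–C2, secured by the tertiary versus primary radical; the insertion site itself is fixed by the quaternary C10.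

Step 11
Reactants: 17 silylalkynyl cycloheptenone
Product: 19 7-ethynyl-3,10-dimethylbicyclo[5.3.0]dec-2-en-1-ol (C1 hydroxyl anti to the C10 methyl), via C-silylated allylic alcohol 18 (not isolated)
Conditions: LiBH(s-Bu)3 (L-Selectride), THF, −78 °C; then MeOH, aq. NaOH, H2O2, 0 °C → rt
Reagents that add atoms: none
Why: Hindered trialkylborohydride reduction: the reagent adds 1,2 to the β,β-disubstituted, twisted enone and should approach C1 along the pseudoequatorial path on the outer face of the chair-like cycloheptenone, anti to the C10–C6 bond and clear of the syn-axial H6 (as in the reduction of 4,4-dimethyl-3-oxo triterpenoids to axial alcohols), which places the hydroxyl pseudoaxial and trans to the C10 methyl; the alkaline methanolic peroxide work-up oxidises the borane and cleaves the alkynyl C–Si bond.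

Step 12
Reactants: 19 allylic alcohol
Product: 20 epoxy alcohol: 2,3-epoxide cis to the C1 hydroxyl, both anti to the C10 methyl; ethynyl on C7
Conditions: VO(acac)2 (cat.), t-BuOOH, CH2Cl2, 0 °C → rt
Reagents that add atoms: tert-butyl hydroperoxide, CC(C)(C)OO
Why: Vanadium-catalysed hydroxyl-directed epoxidation: the C1 vanadate ester delivers the peroxide oxygen to the same face of C2=C3, which is also the face away from the C10 methyl, so C2 and C3 are set cis to the C1 oxygen, and the isolated terminal alkyne is not oxidised.

Step 13
Reactants: 20 epoxy alcohol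
Product: 21 C1 triethylsilyl ether of 20
Conditions: Et3SiOTf, 2,6-lutidine, CH2Cl2, −78 °C
Reagents that add atoms: triethylsilyl trifluoromethanesulfonate, CC[Si](CC)(CC)OS(=O)(=O)C(F)(F)F
Why: A silyl triflate with a hindered pyridine base silylates the crowded secondary alcohol at low temperature without opening the epoxide, and the triethylsilyl ether protects C1 through the organometallic and hydride steps.

Step 14
Reactants: 21 silyl ether
Product: 22 ynoate: C7–C11≡C12–CO2Me
Conditions: n-BuLi, THF, −78 °C; ClCO2Me, −78 → −20 °C
Reagents that add atoms: methyl chloroformate, COC(=O)Cl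
Why: Deprotonation of the terminal alkyne and C-acylation of the lithium acetylide with methyl chloroformate; at −78 °C neither the trisubstituted epoxide nor the silyl ether reacts.

Step 15
Reactants: 22 ynoate
Product: 23 (Z)-enoate: C7–C11(CH3)=C12H–CO2Me with C7 and the ester cis
Conditions: Me2CuLi (from MeLi and CuBr·SMe2), THF, −78 °C; MeOH, then aq. NH4Cl, −78 °C
Reagents that add atoms: lithium dimethylcuprate, [Li+].C[Cu-]C (made in the flask from methyllithium, [Li]C)
Why: Conjugate addition of the Gilman reagent to the ynoate is a syn carbocupration, and protonation of the vinylcopper species at −78 °C with retention leaves the new methyl cis to H12 and C7 cis to the ester, which sets the 11Z geometry; the hindered epoxide is not opened at this temperature.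

Step 16
Reactants: 23 (Z)-enoate
Product: 24 (Z)-allylic alcohol: C7–C11(CH3)=C12H–CH2OH
Conditions: i-Bu2AlH (DIBAL-H), CH2Cl2, −78 °C
Reagents that add atoms: none
Why: Aluminium hydride reduction of the conjugated ester to the allylic alcohol at low temperature, which keeps the Z geometry and spares the epoxide and silyl ether.

Step 17
Reactants: 24 (Z)-allylic alcohol
Product: 26 methyl (11Z,13E)-dienoate C7–C11(CH3)=C12H–C13H=C14H–CO2Me, via Z-enal 25 (not isolated)
Conditions: MnO2, Ph3P=CHCO2Me, CH2Cl2, rt
Reagents that add atoms: methyl (triphenylphosphoranylidene)acetate, COC(=O)C=P(c1ccccc1)(c1ccccc1)c1ccccc1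
Why: Tandem oxidation–Wittig reaction: MnO2 oxidises only the allylic alcohol and the Z-enal is trapped as it forms by the ester-stabilised ylide, which gives the E alkene at C13=C14 and avoids handling the isomerisation-prone Z-enal.

Step 18
Reactants: 26 dienoate
Product: 27 C1 triethylsilyl ether of the diol, with the tertiary C15 carbinol in place
Conditions: MeLi, CeCl3, THF, −78 → 0 °C
Reagents that add atoms: methyllithium, [Li]C (both C15 methyl groups)
Why: Double 1,2-addition of the methylcerium reagent to the ester carbonyl gives the dimethyl carbinol; the weakly basic organocerium suppresses enolisation of the intermediate methyl ketone and conjugate addition, and the epoxide survives at low temperature.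

Step 19
Reactants: 27 silyl ether
Product: 28 diol: C1 and C15 hydroxyls
Conditions: Bu4NF, THF, 0 °C → rt
Reagents that add atoms: none
Why: Fluoride-induced cleavage of the Si–O bond frees the C1 hydroxyl under conditions that leave the epoxide, the diene and the tertiary allylic alcohol untouched.

Step 20
Reactants: 28 diol
Product: 29 CNP0265175.1
Conditions: Ac2O, pyridine, DMAP (cat.), CH2Cl2, 0 °C
Reagents that add atoms: acetic anhydride, CC(=O)OC(C)=O
Why: DMAP-catalysed acylation discriminates between the secondary C1 hydroxyl and the tertiary C15 hydroxyl, which acylates far more slowly, so a slight excess of anhydride at low temperature should give the monoacetate.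

**Compound list**

1 | (R)-carvone | CC1=CC[C@@H](C(C)=C)CC1=O | starting material
2 | (R)-10-hydroxycarvone | CC1=CC[C@@H](C(=C)CO)CC1=O | intermediate
3 | triethylsilyl ether of 2 | CC1=CC[C@@H](C(=C)CO[Si](CC)(CC)CC)CC1=O | intermediate
4 | iodomethane | IC | starting material
5 | 6-methyl derivative of 3 (both epimers at the new centre) | CC1=CC[C@@H](C(=C)CO[Si](CC)(CC)CC)C(C)C1=O | intermediate
6 | allyl bromide | C=CCBr | starting material
7 | 6-allyl-6-methyl derivative of 3 (allyl trans to the 5-substituent) | CC1=CC[C@@H](C(=C)CO[Si](CC)(CC)CC)[C@](C)(CC=C)C1=O | intermediate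
8 | trans-fused bicyclic dienone (C3=C4, C7=C8, CH2OSiEt3 on C7) | CC1=CC[C@H]2C(CO[Si](CC)(CC)CC)=CC[C@]2(C)C1=O | intermediate
9 | saturated trans-hydrindanone (C3 and C7 mixtures) | CC1CC[C@H]2C(CO[Si](CC)(CC)CC)CC[C@]2(C)C1=O | intermediate
10 | keto aldehyde (C3 and C7 mixtures) | CC1CC[C@H]2C(C=O)CC[C@]2(C)C1=O | intermediate
11 | equilibrated keto aldehyde, CHO cis to H6 (not isolated) | CC1CC[C@H]2[C@H](C=O)CC[C@]2(C)C1=O | intermediate
12 | 7-ethynyl-3,10-dimethyl trans-hydrindan-1-one | CC1CC[C@H]2[C@H](C#C)CC[C@]2(C)C1=O | intermediate
13 | trimethylsilyl enol ether C1=C3 with C7 (trimethylsilyl)ethynyl group | C[Si](C)(C)OC1=C(C)CC[C@H]2[C@H](C#C[Si](C)(C)C)CC[C@]12C | intermediate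
14 | diiodomethane | ICI | starting material
15 | siloxycyclopropane, C2 bridging C1 and C3 (not isolated) | C[Si](C)(C)OC12CC1(C)CC[C@H]1[C@H](C#C[Si](C)(C)C)CC[C@]21C | intermediate
16 | 3-chloro-3-methyl cycloheptanone (not isolated) | O=C1CC(C)(Cl)CC[C@H]2[C@H](C#C[Si](C)(C)C)CC[C@]12C | intermediate
17 | trans-fused 3,10-dimethyl-7-[(trimethylsilyl)ethynyl]bicyclo[5.3.0]dec-2-en-1-one | O=C1C=C(C)CC[C@H]2[C@H](C#C[Si](C)(C)C)CC[C@]12C | intermediate
18 | C-silylated allylic alcohol, C1–OH anti to the C10 methyl (not isolated) | O[C@@H]1C=C(C)CC[C@H]2[C@H](C#C[Si](C)(C)C)CC[C@]12C | intermediate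
19 | 7-ethynyl-3,10-dimethylbicyclo[5.3.0]dec-2-en-1-ol, C1–OH anti to the C10 methyl | O[C@@H]1C=C(C)CC[C@H]2[C@H](C#C)CC[C@]12C | intermediate
20 | 2,3-epoxy alcohol, epoxide cis to the C1 hydroxyl | O[C@@H]1[C@@H]2O[C@]2(C)CC[C@H]2[C@H](C#C)CC[C@]12C | intermediate
21 | C1 triethylsilyl ether of 20 | CC[Si](CC)(CC)O[C@@H]1[C@@H]2O[C@]2(C)CC[C@H]2[C@H](C#C)CC[C@]12C | intermediate
22 | ynoate | CC[Si](CC)(CC)O[C@@H]1[C@@H]2O[C@]2(C)CC[C@H]2[C@H](C#CC(=O)OC)CC[C@]12C | intermediate
23 | (Z)-enoate | CC[Si](CC)(CC)O[C@@H]1[C@@H]2O[C@]2(C)CC[C@H]2[C@H](/C(C)=C\C(=O)OC)CC[C@]12C | intermediate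
24 | (Z)-allylic alcohol | CC[Si](CC)(CC)O[C@@H]1[C@@H]2O[C@]2(C)CC[C@H]2[C@H](/C(C)=C\CO)CC[C@]12C | intermediate
25 | (Z)-enal (not isolated) | CC[Si](CC)(CC)O[C@@H]1[C@@H]2O[C@]2(C)CC[C@H]2[C@H](/C(C)=C\C=O)CC[C@]12C | intermediate
26 | methyl (11Z,13E)-dienoate | CC[Si](CC)(CC)O[C@@H]1[C@@H]2O[C@]2(C)CC[C@H]2[C@H](/C(C)=C\C=C\C(=O)OC)CC[C@]12C | intermediate
27 | C1 triethylsilyl ether of the diol | CC[Si](CC)(CC)O[C@@H]1[C@@H]2O[C@]2(C)CC[C@H]2[C@H](/C(C)=C\C=C\C(C)(C)O)CC[C@]12C | intermediate
28 | diol (C1 and C15 hydroxyls) | O[C@@H]1[C@@H]2O[C@]2(C)CC[C@H]2[C@H](/C(C)=C\C=C\C(C)(C)O)CC[C@]12C | intermediate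
29 | CNP0265175.1 | CC(=O)O[C@@H]1[C@@H]2O[C@]2(C)CC[C@H]2[C@H](/C(C)=C\C=C\C(C)(C)O)CC[C@]12C | target

**Totals**

Total step count: 20.
Longest linear sequence: 20 steps, from 1 to 29; the route has no convergent branch.

**Steps most likely to fail**

Step 11. Hydride delivery to the other face of C1, or competing conjugate reduction, would erode or invert the C1 configuration on which the directed epoxidation depends. The fallback sets out from 17. A Luche reduction (NaBH4, CeCl3·7H2O, MeOH, −78 °C) uses a small hydride that should enter along the axial path anti to the C10 methyl and give the C1-epimeric allylic alcohol F1. A Mitsunobu reaction (PPh3, DIAD, 4-nitrobenzoic acid, toluene, 0 °C → rt) then inverts C1 by SN2 displacement to give the 4-nitrobenzoate F2. K2CO3 in MeOH cleaves both the ester and the alkynyl silyl group, which returns to the route at 19. Any C1 epimer formed in step 11 itself can be fed into the same inversion, so either sense of attack ends at 19.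

Step 10. Sluggish methylene transfer to the crowded tetrasubstituted enol ether beside the quaternary C10, or loss of the enol ether to the Lewis-acidic zinc and iron salts before it is cyclopropanated, would return ketone instead of ring-enlarged product. The fallback sets out from 12 and inserts the same carbon between C1 and C3 by diazoalkane homologation. Me3SiCHN2 with BF3·OEt2 (CH2Cl2, −78 °C → rt, then K2CO3, MeOH to remove the α-silyl group) adds to the carbonyl, and the less substituted C3 should migrate in preference to the quaternary C10, giving the cycloheptanone F3. Dehydrogenation with 2-iodoxybenzoic acid (DMSO, 70 °C) can place the double bond only toward C2, because C10 bears no hydrogen, and gives the ethynyl enone F4. The conditions of step 11 convert F4 into 19, where the route is rejoined.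

Step 1. The ene step may also take the ring methine hydrogen, and the primary allylic alcohol may be oxidised on to the enal, so the oxidation may be unselective and low in conversion to 2. The fallback sets out from 1. Ene chlorination with hypochlorous acid generated from Ca(OCl)2 and solid CO2 (CH2Cl2/H2O, 0 °C) gives 10-chlorocarvone F5. KOAc in DMF displaces the allylic chloride to give 10-acetoxycarvone F6, and K2CO3 in MeOH at 0 °C releases 2, where the route is rejoined.

**Further compounds**

F1 | step 11 | C1-epimeric allylic alcohol (C1–OH syn to the C10 methyl), C-silylated alkyne | O[C@H]1C=C(C)CC[C@H]2[C@H](C#C[Si](C)(C)C)CC[C@]12C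
F2 | step 11 | C1-inverted 4-nitrobenzoate, C-silylated alkyne | O=C(O[C@@H]1C=C(C)CC[C@H]2[C@H](C#C[Si](C)(C)C)CC[C@]12C)c1ccc(cc1)[N+](=O)[O-]
F3 | step 10 | 7-ethynyl-3,10-dimethylbicyclo[5.3.0]decan-1-one (C3 mixture) | O=C1CC(C)CC[C@H]2[C@H](C#C)CC[C@]12C
F4 | step 10 | 7-ethynyl-3,10-dimethylbicyclo[5.3.0]dec-2-en-1-one | O=C1C=C(C)CC[C@H]2[C@H](C#C)CC[C@]12C
F5 | step 1 | (R)-10-chlorocarvone | CC1=CC[C@@H](C(=C)CCl)CC1=O
F6 | step 1 | (R)-10-acetoxycarvone | CC1=CC[C@@H](C(=C)COC(C)=O)CC1=O
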